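Its constants belong to no real substance; what happens was integrated by code.

The amounts to check before anything else are the protic impurity and the electrophile: 0.0500 M of the first against 0.050 M of the second, so the two are charged about equally. The electrophile reacts with the nucleophile to give target, and with the protic impurity to give quenched substrate. Protons from the first route and from the fed buffer acid are shared between the nucleophile and the buffer base.

electrophile 0.050 M; nucleophile 1.30 equiv; buffer base 3.00 equiv; buffer acid 0.100 equiv (fed, over 4.0 s); protic impurity 0.0500 M; time 8.0 s; the fed solution adds 0.10 times the starting volume

    electrophile + nucleophile → acid + target + leaving group (k1 = 3.3 M⁻¹ s⁻¹)
    protonated nucleophile ⇌ nucleophile + acid, settled at all times (K2 = 1.3 × 10⁻⁹ M)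
    buffer acid ⇌ buffer base + acid, settled at all times (K3 = 5.0 × 10⁻⁸ M)
    electrophile + protic impurity → quenched substrate (k4 = 25 M⁻¹ s⁻¹)

- acid is the free proton; pH is minus the decimal logarithm of its molar concentration
- charges are per starting volume, the dose included; the dosed solution carries all of it
- run time (flask): 8.0 s

- part of the electrophile that has reacted at 8.0 s
- pH of the solution at 8.0 s

The bench rule is pseudo-first-order: hold each partner at its charged amount and count lifetimes of the electrophile. At those amounts the impurity route has a half-life of 0.55 s, shorter than the 3.2 s of the nucleophile route. The two rates together give a lifetime of 0.683 s. The run lasts 11.7 lifetimes, so the rule leaves <0.001% of the electrophile.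

The rule needs a partner that stays near its charge, and the impurity does not. The ratio that shows this is the impurity capacity, the impurity charge over the electrophile charge, which for a ratio up to one is the largest part of the electrophile the impurity can consume: 100%. On this route impurity and electrophile therefore fall together. With the impurity route by itself and equal charges, and dilution by the feed left aside, the second-order form leaves 9.09%. My own reckoning stops there: I expect the electrophile left to lie between those two figures, and I give no pH by hand.

The forecast names 98% reacted and pH 9.3, holding that “The impurity consumes most of the electrophile quickly”.

The simulation gives 98.5% reacted and pH 9.35, so the forecast stands on both counts. In this flask, with a capacity of 100%, 77.7% of the electrophile became quenched substrate, and 22.3% of the impurity charge remained. The neighbour flask, charged with 0.013 M of impurity, has a capacity of 26.0%. Its quenched substrate reached 25.7%, matching that capacity, with its impurity down to 1.17% of charge. Target in the neighbour flask reached 44.0%, more than the 20.8% of this flask, while 30% of its electrophile was still there.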